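All constants were drawn at random within sensible limits; what happens was integrated by code.

Your stirred vessel holds Q and E from the start, G arrives in portions, and you want to know how much X stands free at the end of each run.

common to all: Q 2.50 equiv; E 0.2 mol%; time 4.0 min
- south-west: G 0.015 M (in portions, 4); the portions of G follow each other after 6.0 s, the first at the start
- south-east: G 0.030 M (in portions, 4); the portions of G follow each other after 6.0 s, the first at the start
- south: G 0.060 M (in portions, 4); the portions of G follow each other after 6.0 s, the first at the start
- north-west: G 0.12 M (in portions, 4); the portions of G follow each other after 6.0 s, the first at the start
- east: G 0.25 M (in portions, 4); the portions of G follow each other after 6.0 s, the first at the start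

    Z ⇌ X, rate k1*(cs1 - [X]) while solid is left; crystals form when [X] > cs1 (cs1 = 0.15 M, k1 = 1.1 s⁻¹)
    Q + E → D + J (k2 = 0.061 L mol⁻¹ s⁻¹)
    G + Q + D → D + X (k3 = 340 L² mol⁻² s⁻¹)

- amounts and yields of X count Z too
- given per volume of solution although it is solid: Z
- the concentration of X that is asked is that of its free form alone
- "hardly changes" means that all values lie within two and a half points (for a concentration: within two and a half percent of the largest)
- run time (south-west): 4.0 min

1. [X] (only what is free in solution) at the end for south-west, south-east, south, north-west, east, in this order
2. how the row runs (rises all the way / falls all the way / rises, then falls / falls, then rises / hardly changes)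

Here is my own reckoning, as a ladder from the fastest rung to the slowest. Feeding G takes 18.0 s, while the exchange between crystals and solution has a time constant of 0.909 s, which is far shorter. So I take that step, faster than the feeding, as settled, and free [X] stops at 0.15 M while crystals stand. East is charged above that level, and north-west below it. The feeding is in turn much shorter than the run of 4.0 min, so I treat G as charged at once.

Next comes activation: step 3 needs D, and the vessel starts with E. With [Q] held as charged this step is pseudo-first-order, and the quantity to carry is the activation half-life, the time for Q to turn half of E into D, ln(2)/(k2[Q]). In south-west 5.05 min is longer than the run. The top rung in south-west is the turnover time with the whole catalyst as D, 43.6 min, longer still.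

Integrating the growing [D] shows that the run first loses a waiting time, 185 s in south-west. In south-west that leaves 55.3 s of effective time, so I reckon conversion there at 2.09%. In east both rungs drop below the run, to 18.2 s and 9.41 s.

The same sum gives a row of 3.14 × 10⁻⁴ M, 0.00403 M, 0.0350 M, 0.119 M and, capped, 0.150 M. These values hold [Q] as charged, although each G costs one Q.

The forecast reads 3.100 × 10⁻⁴ M, 0.0038 M, 0.031 M, 0.114 M and 0.15 M, and says the row rises all the way, on the ground that “conversion climbs very steeply with loading”. At south and north-west it lies below mine.

The simulation gives 3.11 × 10⁻⁴ M, 0.00390 M, 0.0316 M, 0.115 M and 0.150 M, and the row rises all the way. In south-west the half-life of E reads 5.1 min at 4.00 min, longer than the run; the carried half-life predicts 57.8% of the catalyst still as E, and the flask holds 57.9% with X at 2.08% of the G charged. In south-east the carried half-life is 2.53 min, shorter than the run; it predicts 33.4% as E, and that flask holds 34.1% with X at 13.0% of the G charged.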